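The synthesis rests on cutting ring A at C2–C3 and the ring fusion at C5–C10 (halimane numbering). In one operation the lithium enolate of an acyclic (E)-enone, which carries the whole side chain, adds to a dienyl aldehyde ester (aldol, C2–C3), and the resulting decatrienone closes by an intramolecular Diels–Alder reaction (C5–C10 and C8–C9). The step exploits the C1=C10 alkene of ring A, carried as a C1 ketone that activates the C9=C10 dienophile and sits in the tether, and the cyclohexane ring B, which is the Diels–Alder ring. C4, set by an enzyme, relays C5, C8 and C9 in that event.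

Key step: step 9

Remark: halimane numbering (C1–C20) of the target is used for every intermediate.
Remark: the esterase in step 7 is assumed to hydrolyse the ester group of 13 that leads to (R)-14.

Step 1
Reactants: 1 geranyl acetate
Product: 3 (2E)-3-methyl-6-oxohex-2-en-1-yl acetate, via 6,7-ozonide 2 (not isolated)
Conditions: O3 (1 equiv, indicator dye end point), CH2Cl2, −78 °C; then Me2S, −78 → 23 °C
Reagents that add atoms: ozone O=[O+][O-]
Why: Ozonolysis with reductive work-up should cleave the electron-rich 6,7-alkene before the 2,3-alkene, which the allylic acetate deactivates, provided ozone is limited to one equivalent; no stereocentre is formed.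

Step 2
Reactants: 3 (2E)-3-methyl-6-oxohex-2-en-1-yl acetate
Product: 5 (2E)-3-methylhept-2-en-6-yn-1-ol, via enyne acetate 4 (not isolated)
Conditions: dimethyl (1-diazo-2-oxopropyl)phosphonate, K2CO3, MeOH, 0 → 23 °C
Reagents that add atoms: dimethyl (1-diazo-2-oxopropyl)phosphonate COP(=O)(OC)C(=[N+]=[N-])C(C)=O
Why: The Ohira–Bestmann homologation turns the aldehyde into the terminal alkyne, and the methanolic carbonate cleaves the acetate in the same flask, which is wanted because an acetate would not survive the later enolate steps.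

Step 3
Reactants: 5 (2E)-3-methylhept-2-en-6-yn-1-ol
Product: 6 tert-butyldimethyl{[(2E)-3-methylhept-2-en-6-yn-1-yl]oxy}silane
Conditions: TBSCl, imidazole, DMF, 23 °C
Reagents that add atoms: tert-butyldimethylsilyl chloride CC(C)(C)[Si](C)(C)Cl
Why: Silylation of the primary allylic alcohol gives an ether that should tolerate AlMe3, LiN(i-Pr)2, heat and the palladium-catalysed reduction.

Step 4
Reactants: 6 tert-butyldimethyl{[(2E)-3-methylhept-2-en-6-yn-1-yl]oxy}silane
Product: 8 (3E,7E)-9-(tert-butyldimethylsilyloxy)-4,7-dimethylnona-3,7-dien-2-one, via alkenylalane 7 (not isolated)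
Conditions: AlMe3, Cp2ZrCl2 (20 mol %), CH2Cl2, 0 → 23 °C; then AcCl, Pd(PPh3)4 (3 mol %), THF, 0 °C
Reagents that add atoms: trimethylaluminium C[Al](C)C; acetyl chloride CC(=O)Cl
Why: Zirconium-catalysed syn-carboalumination of the terminal alkyne (Negishi carboalumination) puts methyl and aluminium cis on the new C9=C10 bond, and acylation of the alkenylalane with retention gives the (E)-enone whose geometry later fixes C9.

Step 5
Reactants: 9 dimethyl malonate; 10 (2E)-pent-2-enal
Product: 11 dimethyl 2-[(2E)-pent-2-en-1-ylidene]propanedioate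
Conditions: TiCl4, pyridine, THF, 0 → 23 °C
Reagents that add atoms: none
Why: Knoevenagel condensation under TiCl4/pyridine should add the malonate 1,2 to the enal rather than 1,4 and dehydrate to the dienylidene malonate.

Step 6
Reactants: 11 dimethyl 2-[(2E)-pent-2-en-1-ylidene]propanedioate
Product: 13 dimethyl 2-methyl-2-[(1E,3E)-penta-1,3-dien-1-yl]propanedioate, via sodium trienolate 12 (not isolated)
Conditions: NaH, THF–DMF, 0 °C; then MeI, 0 → 23 °C
Reagents that add atoms: iodomethane CI
Why: Deconjugative α-alkylation of the extended malonate enolate should place the methyl group on C4, which becomes quaternary but is still prochiral, and move the unsaturation into the mainly (E,E)-diene.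

Step 7
Reactants: 13 dimethyl 2-methyl-2-[(1E,3E)-penta-1,3-dien-1-yl]propanedioate
Product: 14 (2R,3E,5E)-2-(methoxycarbonyl)-2-methylhepta-3,5-dienoic acid
Conditions: pig liver esterase, phosphate buffer (pH 7.5), DMSO (5 vol %), 25 °C
Reagents that add atoms: water O
Why: Enzymatic desymmetrisation (hydrolysis of one of two enantiotopic ester groups of a disubstituted malonate) sets C4, the only stereocentre of the route that is introduced by a catalyst.

Step 8
Reactants: 14 (2R,3E,5E)-2-(methoxycarbonyl)-2-methylhepta-3,5-dienoic acid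
Product: 16 methyl (2R,3E,5E)-2-formyl-2-methylhepta-3,5-dienoate, via acid chloride 15 (not isolated)
Conditions: (COCl)2, DMF (cat.), CH2Cl2, 0 °C; then LiAlH(O-t-Bu)3, THF, −78 °C
Reagents that add atoms: none
Why: Partial reduction of the acid chloride with the hindered hydride (Rosenmund-type reduction) should stop at the non-enolisable aldehyde and spare the methyl ester, and C4 cannot epimerise because it is quaternary.

Step 9
Reactants: 8 (3E,7E)-9-(tert-butyldimethylsilyloxy)-4,7-dimethylnona-3,7-dien-2-one; 16 methyl (2R,3E,5E)-2-formyl-2-methylhepta-3,5-dienoate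
Product: 20 methyl (3S,4R,5S,8R,9S,10S,13E)-15-(tert-butyldimethylsilyloxy)-1-oxo-3-(triethylsilyloxy)halima-6,13-dien-18-oate (cis-fused), via lithium dienolate 17 (not isolated), via lithium aldolate 18 (not isolated), via silyl ether trienone 19 (not isolated)
Conditions: LiN(i-Pr)2, THF, −78 °C; 16, −78 °C; Et3SiCl, −78 → 0 °C; volatiles removed, PhMe, BHT, 120 °C (sealed vessel)
Reagents that add atoms: chlorotriethylsilane CC[Si](Cl)(CC)CC
Why: Kinetic deprotonation of 8 at the C2 methyl gives the cross-conjugated lithium dienolate, which adds to the non-enolisable aldehyde 16 (aldol addition, C2–C3), and after O-silylation the 1,7,9-decatrien-3-one 19 undergoes a thermal intramolecular Diels–Alder reaction between the C5=C6–C7=C8 diene and the ketone-activated C9=C10 dienophile (C5–C10 and C8–C9). The closest known reaction types are the lithium aldol addition of methyl ketones to α-quaternary aldehydes and the cycloaddition of decatrienones that carry the activating ketone in the tether, a class that favours the endo, cis-fused mode. Ring B closes as the concerted, suprafacial [4+2] cyclohexene, and ring A closes in the same event as the six-membered tether ring with the C1 ketone endo under the diene, so that H5 and H10 are cis. C3 is set by C4 in the aldol step, because lithium in THF should not chelate aldehyde and ester and the enolate should then enter the dipole-minimised rotamer of 16 past the methyl rather than the dienyl group, which places O3 cis to the ester; C5 and C8 are cis through the (E,E)-diene, and C9 follows from the (E)-enone geometry and the endo mode. The facial sense comes from the chair-like tether, in which the diene is axial at C5, the OSiEt3 group has to be equatorial (an axial one would meet C6) and the ester is therefore axial, which gives 5S,8R,9S from 4R. The step needs C2 over γ-enolisation (kinetic base at −78 °C), endo over exo closure (the small C9 methyl rather than the chain lies under the diene) and the C3-controlled facial selectivity; the minor C3 epimer would give a diastereomer that should be separable.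

Step 10
Reactants: 20 methyl (3S,4R,5S,8R,9S,10S,13E)-15-(tert-butyldimethylsilyloxy)-1-oxo-3-(triethylsilyloxy)halima-6,13-dien-18-oate
Product: 23 methyl (4S,5S,8R,9S,13E)-15-(tert-butyldimethylsilyloxy)-1-(trifluoromethylsulfonyloxy)halima-1(10),2,6,13-tetraen-18-oate, via dienone 21 (not isolated), via lithium trienolate 22 (not isolated)
Conditions: LiN(i-Pr)2 (2.5 equiv), THF, −78 → −20 °C; then PhNTf2, −78 → 23 °C
Reagents that add atoms: N-phenylbis(trifluoromethanesulfonimide) FC(F)(F)S(=O)(=O)N(c1ccccc1)S(=O)(=O)C(F)(F)F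
Why: E1cB loss of triethylsilanolate from the C2 enolate gives the 2-en-1-one, whose only remaining acidic hydrogen is H10 because C4 is quaternary, so O-triflation of the cross-conjugated enolate (enol triflate formation) should fix the C1=C10 bond regiospecifically and erase the temporary C3 and C10 stereocentres.

Step 11
Reactants: 23 methyl (4S,5S,8R,9S,13E)-15-(tert-butyldimethylsilyloxy)-1-(trifluoromethylsulfonyloxy)halima-1(10),2,6,13-tetraen-18-oate
Product: 24 methyl (4S,5S,8R,9S,13E)-15-(tert-butyldimethylsilyloxy)halima-1(10),2,6,13-tetraen-18-oate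
Conditions: Pd(OAc)2 (5 mol %), PPh3, n-Bu3N, HCO2H, DMF, 60 °C
Reagents that add atoms: none
Why: Palladium-catalysed formate reduction of the dienyl triflate should replace OTf by H without moving the double bonds, at a temperature below that at which 1,5-hydrogen shifts of cyclohexadienes would endanger C5.

Step 12
Reactants: 24 methyl (4S,5S,8R,9S,13E)-15-(tert-butyldimethylsilyloxy)halima-1(10),2,6,13-tetraen-18-oate
Product: 25 methyl (4S,5S,8R,9S,13E)-15-(tert-butyldimethylsilyloxy)halima-1(10),13-dien-18-oate
Conditions: 2-nitrobenzenesulfonohydrazide (excess, in portions), Et3N, CH2Cl2, 23 °C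
Reagents that add atoms: none
Why: Diimide reduction is a concerted syn hydrogen transfer whose rate falls steeply with alkene substitution, so the two cis-disubstituted ring alkenes C2=C3 and C6=C7 should be saturated while the trisubstituted C1=C10 and C13=C14 bonds remain, and no stereocentre is created.

Step 13
Reactants: 25 methyl (4S,5S,8R,9S,13E)-15-(tert-butyldimethylsilyloxy)halima-1(10),13-dien-18-oate
Product: 27 methyl (4S,5S,8R,9S,13E)-15-acetoxyhalima-1(10),13-dien-18-oate (CNP0209995.2), via alcohol 26 (not isolated)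
Conditions: n-Bu4NF, THF, 0 → 23 °C; then Ac2O, Et3N, DMAP (cat.), 23 °C
Reagents that add atoms: acetic anhydride CC(=O)OC(C)=O
Why: Fluoride-mediated desilylation followed by acetylation of the primary allylic alcohol in the same flask should give the acetate, while the hindered C4 methyl ester is untouched.

Compound list

1 | geranyl acetate, (2E)-3,7-dimethylocta-2,6-dien-1-yl acetate | CC(C)=CCC/C(C)=C/COC(C)=O | starting material
2 | 6,7-ozonide of 1, (2E)-5-(5,5-dimethyl-1,2,4-trioxolan-3-yl)-3-methylpent-2-en-1-yl acetate | CC1(C)OOC(CC/C(C)=C/COC(C)=O)O1 | intermediate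
3 | (2E)-3-methyl-6-oxohex-2-en-1-yl acetate | O=CCC/C(C)=C/COC(C)=O | intermediate
4 | (2E)-3-methylhept-2-en-6-yn-1-yl acetate | C#CCC/C(C)=C/COC(C)=O | intermediate
5 | (2E)-3-methylhept-2-en-6-yn-1-ol | C#CCC/C(C)=C/CO | intermediate
6 | tert-butyldimethyl{[(2E)-3-methylhept-2-en-6-yn-1-yl]oxy}silane | C#CCC/C(C)=C/CO[Si](C)(C)C(C)(C)C | intermediate
7 | [(1E,5E)-7-(tert-butyldimethylsilyloxy)-2,5-dimethylhepta-1,5-dien-1-yl]dimethylalane | C[Al](C)/C=C(\C)CC/C(C)=C/CO[Si](C)(C)C(C)(C)C | intermediate
8 | (3E,7E)-9-(tert-butyldimethylsilyloxy)-4,7-dimethylnona-3,7-dien-2-one | CC(=O)/C=C(\C)CC/C(C)=C/CO[Si](C)(C)C(C)(C)C | intermediate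
9 | dimethyl malonate | COC(=O)CC(=O)OC | starting material
10 | (2E)-pent-2-enal | CC/C=C/C=O | starting material
11 | dimethyl 2-[(2E)-pent-2-en-1-ylidene]propanedioate | CC/C=C/C=C(C(=O)OC)C(=O)OC | intermediate
12 | sodium trienolate of 11 (deprotonated at C8) | [Na+].[O-]C(OC)=C(C(=O)OC)/C=C/C=C/C | intermediate
13 | dimethyl 2-methyl-2-[(1E,3E)-penta-1,3-dien-1-yl]propanedioate | C/C=C/C=C/C(C)(C(=O)OC)C(=O)OC | intermediate
14 | (2R,3E,5E)-2-(methoxycarbonyl)-2-methylhepta-3,5-dienoic acid | COC(=O)[C@@](C)(C(=O)O)/C=C/C=C/C | intermediate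
15 | methyl (2S,3E,5E)-2-(chlorocarbonyl)-2-methylhepta-3,5-dienoate | COC(=O)[C@@](C)(C(Cl)=O)/C=C/C=C/C | intermediate
16 | methyl (2R,3E,5E)-2-formyl-2-methylhepta-3,5-dienoate | COC(=O)[C@@](C)(C=O)/C=C/C=C/C | intermediate
17 | lithium (3E,7E)-9-(tert-butyldimethylsilyloxy)-4,7-dimethylnona-1,3,7-trien-2-olate | [Li]OC(=C)/C=C(\C)CC/C(C)=C/CO[Si](C)(C)C(C)(C)C | intermediate
18 | lithium aldolate of 8 and 16 (3S,4R; C2–C3 formed) | COC(=O)[C@@](C)([C@@H](O[Li])CC(=O)/C=C(\C)CC/C(C)=C/CO[Si](C)(C)C(C)(C)C)/C=C/C=C/C | intermediate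
19 | methyl (2R,3E,5E)-2-[(1S,4E,8E)-10-(tert-butyldimethylsilyloxy)-5,8-dimethyl-3-oxo-1-(triethylsilyloxy)deca-4,8-dien-1-yl]-2-methylhepta-3,5-dienoate | COC(=O)[C@@](C)([C@@H](O[Si](CC)(CC)CC)CC(=O)/C=C(\C)CC/C(C)=C/CO[Si](C)(C)C(C)(C)C)/C=C/C=C/C | intermediate
20 | methyl (3S,4R,5S,8R,9S,10S,13E)-15-(tert-butyldimethylsilyloxy)-1-oxo-3-(triethylsilyloxy)halima-6,13-dien-18-oate (cis-fused; O3, CO2Me, H5 and H10 on one face) | COC(=O)[C@@]1(C)[C@@H](O[Si](CC)(CC)CC)CC(=O)[C@H]2[C@@H]1C=C[C@@H](C)[C@]2(C)CC/C(C)=C/CO[Si](C)(C)C(C)(C)C | intermediate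
21 | methyl (4S,5S,8R,9S,10S,13E)-15-(tert-butyldimethylsilyloxy)-1-oxohalima-2,6,13-trien-18-oate | COC(=O)[C@@]1(C)C=CC(=O)[C@H]2[C@@H]1C=C[C@@H](C)[C@]2(C)CC/C(C)=C/CO[Si](C)(C)C(C)(C)C | intermediate
22 | lithium 1(10)-en-1-olate of 21 | COC(=O)[C@@]1(C)C=CC(O[Li])=C2[C@@H]1C=C[C@@H](C)[C@]2(C)CC/C(C)=C/CO[Si](C)(C)C(C)(C)C | intermediate
23 | methyl (4S,5S,8R,9S,13E)-15-(tert-butyldimethylsilyloxy)-1-(trifluoromethylsulfonyloxy)halima-1(10),2,6,13-tetraen-18-oate | COC(=O)[C@@]1(C)C=CC(OS(=O)(=O)C(F)(F)F)=C2[C@@H]1C=C[C@@H](C)[C@]2(C)CC/C(C)=C/CO[Si](C)(C)C(C)(C)C | intermediate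
24 | methyl (4S,5S,8R,9S,13E)-15-(tert-butyldimethylsilyloxy)halima-1(10),2,6,13-tetraen-18-oate | COC(=O)[C@@]1(C)C=CC=C2[C@@H]1C=C[C@@H](C)[C@]2(C)CC/C(C)=C/CO[Si](C)(C)C(C)(C)C | intermediate
25 | methyl (4S,5S,8R,9S,13E)-15-(tert-butyldimethylsilyloxy)halima-1(10),13-dien-18-oate | COC(=O)[C@@]1(C)CCC=C2[C@@H]1CC[C@@H](C)[C@]2(C)CC/C(C)=C/CO[Si](C)(C)C(C)(C)C | intermediate
26 | methyl (4S,5S,8R,9S,13E)-15-hydroxyhalima-1(10),13-dien-18-oate | COC(=O)[C@@]1(C)CCC=C2[C@@H]1CC[C@@H](C)[C@]2(C)CC/C(C)=C/CO | intermediate
27 | methyl (4S,5S,8R,9S,13E)-15-acetoxyhalima-1(10),13-dien-18-oate (CNP0209995.2) | COC(=O)[C@@]1(C)CCC=C2[C@@H]1CC[C@@H](C)[C@]2(C)CC/C(C)=C/COC(C)=O | target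

Total step count: 13.
Longest linear sequence: 9 steps (steps 1–4 and 9–13; the other branch, steps 5–8 and 9–13, is equally long).

Steps most likely to fail

Step 9. The aldol addition may show poor facial selectivity at C3 (lithium chelation of aldehyde and ester would invert it), and the cycloaddition would pass this on as the wrong relationship between C4 and C5/C8/C9. The open-chain silyloxy ketone may also lose silanol before the slow cycloaddition of the trisubstituted dienophile takes place. Fallback: the two events are separated and put under reagent and Lewis acid control. Starting from 8 and 16, a boron aldol addition with chlorodiisopinocampheylborane of the matched handedness (Et3N, Et2O, −78 °C, oxidative work-up) gives the isolated hydroxy trienone F1. Silylation of F1 with Et3SiOTf and 2,6-lutidine gives 19 as an isolated compound. Me2AlCl in CH2Cl2 at −40 → 0 °C then promotes the endo cycloaddition, and the route is rejoined at 20.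

Step 12. Diimide may reduce the hindered C6=C7 bond incompletely, or begin to reduce the trisubstituted C1=C10 and C13=C14 bonds once a large excess is used. Fallback: the two reductions are staged so that each faces less competition. Starting from 20, hydrogenation over RhCl(PPh3)3 (H2, PhH–EtOH) saturates C6=C7 while no other di- or monosubstituted alkene is present and gives the 6,7-dihydro ketone F2. Elimination and triflation as in step 10 give the dienyl triflate F3, and formate reduction as in step 11 gives the ring diene F4. The single unhindered C2=C3 bond of F4 is then reduced with diimide, and the route is rejoined at 25.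

Step 7. The esterase may differentiate the two ester groups of 13 with low selectivity or in the opposite sense, which would erode or invert the absolute configuration of the whole route. Fallback: the hydrolytic desymmetrisation is replaced by a catalytic reductive one. Starting from 13, zinc-catalysed enantioselective hydrosilylation of one ester group (ZnEt2, a chiral tetradentate aminophenol ligand chosen for the R product, HSi(OEt)3, then aqueous work-up) gives the hydroxy ester F5. Oxidation of F5 with Dess–Martin periodinane rejoins the route at 16.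

Further compounds

F1 | step 9 | methyl (2R,3E,5E)-2-[(1S,4E,8E)-10-(tert-butyldimethylsilyloxy)-1-hydroxy-5,8-dimethyl-3-oxodeca-4,8-dien-1-yl]-2-methylhepta-3,5-dienoate | COC(=O)[C@@](C)([C@@H](O)CC(=O)/C=C(\C)CC/C(C)=C/CO[Si](C)(C)C(C)(C)C)/C=C/C=C/C
F2 | step 12 | methyl (3S,4R,5S,8R,9S,10S,13E)-15-(tert-butyldimethylsilyloxy)-1-oxo-3-(triethylsilyloxy)halim-13-en-18-oate | COC(=O)[C@@]1(C)[C@@H](O[Si](CC)(CC)CC)CC(=O)[C@H]2[C@@H]1CC[C@@H](C)[C@]2(C)CC/C(C)=C/CO[Si](C)(C)C(C)(C)C
F3 | step 12 | methyl (4S,5S,8R,9S,13E)-15-(tert-butyldimethylsilyloxy)-1-(trifluoromethylsulfonyloxy)halima-1(10),2,13-trien-18-oate | COC(=O)[C@@]1(C)C=CC(OS(=O)(=O)C(F)(F)F)=C2[C@@H]1CC[C@@H](C)[C@]2(C)CC/C(C)=C/CO[Si](C)(C)C(C)(C)C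
F4 | step 12 | methyl (4S,5S,8R,9S,13E)-15-(tert-butyldimethylsilyloxy)halima-1(10),2,13-trien-18-oate | COC(=O)[C@@]1(C)C=CC=C2[C@@H]1CC[C@@H](C)[C@]2(C)CC/C(C)=C/CO[Si](C)(C)C(C)(C)C
F5 | step 7 | methyl (2R,3E,5E)-2-(hydroxymethyl)-2-methylhepta-3,5-dienoate | COC(=O)[C@@](C)(CO)/C=C/C=C/C
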